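Ring A of the flavone (C4a, C5, C6, C7, C8, C8a) is a pentasubstituted benzene carrying O1 on C8a, hydrogen on C8, methoxy groups on C7, C6 and C5, and carbon on C4a. The route exploits this by cutting the C8–C8a bond: a squarate-derived cyclobutenone (C8a, C4a, C5, C6) joined to a 1-methoxyvinyl unit (C7, C8) maps onto the pattern atom for atom. Heating the precursor, a 2-alkynyl-3,4-dimethoxy-4-(1-methoxyvinyl)cyclobutenone, opens the four-membered ring to a dienylketene that closes by 6π electrocyclization. One operation thus gives the phenol with the C4–C3–C2–ring B chain ortho to the new hydroxyl. Oxygen transposition and oxidative cyclization finish the pyranone.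

Key step: step 5

Remark on stereochemistry: the target is achiral; the propargylic carbon and C4 of the cyclobutenone are transient stereocentres, so the intermediates are carried as racemates or diastereomer mixtures.

Step 1
Reactants: 1 3,4,5-trimethoxybenzaldehyde; 2 ethynylmagnesium bromide
Product: 3 1-(3,4,5-trimethoxyphenyl)prop-2-yn-1-ol (racemic)
Conditions: THF, 0 °C to rt; then aq NH4Cl
Reagents that add atoms: ethynylmagnesium bromide, C#C[Mg]Br
Why: Grignard 1,2-addition of the magnesium acetylide to the aryl aldehyde gives the secondary propargylic alcohol; the new carbinol stereocentre is formed without control and is kept racemic because step 6 destroys it.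

Step 2
Reactants: 3 1-(3,4,5-trimethoxyphenyl)prop-2-yn-1-ol; 4 tert-butyldimethylsilyl chloride
Product: 5 tert-butyl(dimethyl){[1-(3,4,5-trimethoxyphenyl)prop-2-yn-1-yl]oxy}silane (racemic)
Conditions: TBSCl, imidazole, DMF, rt
Reagents that add atoms: tert-butyldimethylsilyl chloride, CC(C)(C)[Si](C)(C)Cl
Why: Imidazole-mediated O-silylation of a secondary alcohol is routine, and the TBS ether removes the only acidic O–H before the organolithium chemistry of steps 3 and 4.

Step 3
Reactants: 5 silyl-protected propargylic alcohol; 6 dimethyl squarate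
Product: 10 3-[3-(tert-butyldimethylsilyloxy)-3-(3,4,5-trimethoxyphenyl)prop-1-ynyl]-4-methoxycyclobut-3-ene-1,2-dione (racemic), via lithium acetylide 7 (not isolated), via squarate adduct alkoxide 8 (not isolated), via trifluoroacetate ester 9 (not isolated)
Conditions: n-BuLi, THF, −78 °C; add to 6 in THF, −78 °C; TFAA, −78 °C; aq NH4Cl, −78 °C to rt
Reagents that add atoms: dimethyl squarate, COc1c(OC)c(=O)c1=O; water, O
Why: Deprotonation of the terminal alkyne, 1,2-addition of the lithium acetylide to one squarate carbonyl, trifluoroacetylation of the alkoxide and hydrolytic loss of methanol on work-up form the established transposition of squarate esters into 3-substituted 4-alkoxycyclobutenediones, and the anhydride activation avoids the strong aqueous acid that would endanger the silyl ether; the quaternary centre of 8 and 9 is transient.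

Step 4
Reactants: 10 alkynyl methoxy cyclobutenedione; 11 methyl vinyl ether; 12 methyl trifluoromethanesulfonate
Product: 15 2-[3-(tert-butyldimethylsilyloxy)-3-(3,4,5-trimethoxyphenyl)prop-1-ynyl]-3,4-dimethoxy-4-(1-methoxyethenyl)cyclobut-2-en-1-one (diastereomer mixture), via 1-methoxyvinyllithium 13 (not isolated), via tertiary lithium alkoxide 14 (not isolated)
Conditions: 11 (2.0 equiv), t-BuLi (1.5 equiv), THF, −78 to 0 °C, recool to −78 °C; add to 10 in THF, −78 °C; MeOTf, −78 to 0 °C; aq NaHCO3; Et3N-deactivated silica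
Reagents that add atoms: methyl vinyl ether, COC=C; methyl trifluoromethanesulfonate, COS(=O)(=O)C(F)(F)F
Why: α-Lithiation of methyl vinyl ether and 1,2-addition of the vinyllithium at −78 °C should occur at the carbonyl next to the methoxy-bearing carbon, the more electrophilic one because the other carbonyl is deactivated as a vinylogous ester, and the tertiary lithium alkoxide is then O-methylated in the same flask by methyl triflate; the new quaternary stereocentre forms unselectively and is erased in step 5.

Step 5
Reactants: 15 4-methoxy-4-(1-methoxyethenyl)cyclobutenone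
Product: 18 2-[3-(tert-butyldimethylsilyloxy)-3-(3,4,5-trimethoxyphenyl)prop-1-ynyl]-3,4,5-trimethoxyphenol (racemic), via dienylketene 16 (not isolated), via cyclohexadienone 17 (not isolated)
Conditions: PhMe (degassed, 0.02 M), 110 °C
Reagents that add atoms: none
Why: Heat breaks the C1–C4 bond of the cyclobutenone in a conrotatory 4π electrocyclic opening to give dienylketene 16, whose ketene carbon (future C8a) then bonds to the terminal CH2 of the methoxyvinyl group (future C8) in a thermal 6π electrocyclization; enolization of cyclohexadienone 17 gives the phenol. The closest known reaction type is the thermal ring expansion of 4-alkenyl-4-alkoxycyclobutenones made from squarate esters, which delivers highly oxygenated phenols. Ring A is closed as a six-membered carbocycle by disrotatory 6π closure of a ketene-containing triene, and aromatisation makes the step irreversible. No stereocentre is created, and the cyclobutenone stereocentre is erased, so the diastereomers of 15 converge on one racemic product. The selectivity needed is torquoselectivity: the C4 methoxy group, the stronger donor, should rotate outward and thereby turn the methoxyvinyl group inward next to the ketene, giving the (Z)-dienylketene that can cyclise faster than the ketene is intercepted. Regiochemistry cannot vary because every ring carbon already carries its final substituent, and the alkynyl group on the carbon that becomes C4a is a spectator.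

Step 6
Reactants: 18 ortho-alkynyl phenol
Product: 20 (E)-1-(6-hydroxy-2,3,4-trimethoxyphenyl)-3-(3,4,5-trimethoxyphenyl)prop-2-en-1-one, via propargylic alcohol 19 (not isolated)
Conditions: TsOH·H2O (0.5 equiv), 1,4-dioxane/H2O (9:1), 60 °C
Reagents that add atoms: water, O
Why: Aqueous sulfonic acid cleaves the secondary silyl ether and then effects a Meyer–Schuster rearrangement, since ionisation of propargylic alcohol 19 gives an allenyl cation strongly stabilised by the 2,4,6-oxygenated ring A, water adds at the ring A terminus and the allenol tautomerises to the thermodynamically favoured (E)-enone; Markovnikov hydration of the electron-rich alkyne followed by β-elimination would lead to the same chalcone.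

Step 7
Reactants: 20 2'-hydroxychalcone
Product: 22 5,6,7-trimethoxy-2-(3,4,5-trimethoxyphenyl)-4H-chromen-4-one (target), via flavanone 21 (not isolated)
Conditions: I2 (0.1 equiv), DMSO, 130 °C
Reagents that add atoms: none
Why: Iodine in hot DMSO is the standard oxidative cyclisation of 2'-hydroxychalcones to flavones: oxa-Michael closure gives flavanone 21, α-iodination and loss of HI install the C2–C3 double bond, DMSO reoxidises HI to I2, and any 21 already formed in step 6 converges on the same product.

Compound list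
1 | 3,4,5-trimethoxybenzaldehyde | COc1cc(C=O)cc(OC)c1OC | starting material
2 | ethynylmagnesium bromide | C#C[Mg]Br | starting material
3 | 1-(3,4,5-trimethoxyphenyl)prop-2-yn-1-ol (racemic) | C#CC(O)c1cc(OC)c(OC)c(OC)c1 | intermediate
4 | tert-butyldimethylsilyl chloride | CC(C)(C)[Si](C)(C)Cl | starting material
5 | tert-butyl(dimethyl){[1-(3,4,5-trimethoxyphenyl)prop-2-yn-1-yl]oxy}silane (racemic) | C#CC(O[Si](C)(C)C(C)(C)C)c1cc(OC)c(OC)c(OC)c1 | intermediate
6 | dimethyl squarate (3,4-dimethoxycyclobut-3-ene-1,2-dione) | COc1c(OC)c(=O)c1=O | starting material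
7 | lithium acetylide of 5 (racemic) | [Li]C#CC(O[Si](C)(C)C(C)(C)C)c1cc(OC)c(OC)c(OC)c1 | intermediate
8 | lithium 1-[3-(tert-butyldimethylsilyloxy)-3-(3,4,5-trimethoxyphenyl)prop-1-ynyl]-2,3-dimethoxy-4-oxocyclobut-2-en-1-olate (diastereomer mixture) | [Li]OC1(C#CC(O[Si](C)(C)C(C)(C)C)c2cc(OC)c(OC)c(OC)c2)C(OC)=C(OC)C1=O | intermediate
9 | 1-[3-(tert-butyldimethylsilyloxy)-3-(3,4,5-trimethoxyphenyl)prop-1-ynyl]-2,3-dimethoxy-4-oxocyclobut-2-en-1-yl trifluoroacetate (diastereomer mixture) | O=C(OC1(C#CC(O[Si](C)(C)C(C)(C)C)c2cc(OC)c(OC)c(OC)c2)C(OC)=C(OC)C1=O)C(F)(F)F | intermediate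
10 | 3-[3-(tert-butyldimethylsilyloxy)-3-(3,4,5-trimethoxyphenyl)prop-1-ynyl]-4-methoxycyclobut-3-ene-1,2-dione (racemic) | COC1=C(C#CC(O[Si](C)(C)C(C)(C)C)c2cc(OC)c(OC)c(OC)c2)C(=O)C1=O | intermediate
11 | methyl vinyl ether | COC=C | starting material
12 | methyl trifluoromethanesulfonate | COS(=O)(=O)C(F)(F)F | starting material
13 | 1-methoxyvinyllithium | [Li]C(=C)OC | intermediate
14 | lithium 3-[3-(tert-butyldimethylsilyloxy)-3-(3,4,5-trimethoxyphenyl)prop-1-ynyl]-2-methoxy-1-(1-methoxyethenyl)-4-oxocyclobut-2-en-1-olate (diastereomer mixture) | [Li]OC1(C(OC)=C)C(OC)=C(C#CC(O[Si](C)(C)C(C)(C)C)c2cc(OC)c(OC)c(OC)c2)C1=O | intermediate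
15 | 2-[3-(tert-butyldimethylsilyloxy)-3-(3,4,5-trimethoxyphenyl)prop-1-ynyl]-3,4-dimethoxy-4-(1-methoxyethenyl)cyclobut-2-en-1-one (diastereomer mixture) | O=C1C(C#CC(O[Si](C)(C)C(C)(C)C)c2cc(OC)c(OC)c(OC)c2)=C(OC)C1(OC)C(OC)=C | intermediate
16 | (3Z)-2-[3-(tert-butyldimethylsilyloxy)-3-(3,4,5-trimethoxyphenyl)prop-1-ynyl]-3,4,5-trimethoxyhexa-1,3,5-trien-1-one (racemic) | O=C=C(C#CC(O[Si](C)(C)C(C)(C)C)c1cc(OC)c(OC)c(OC)c1)/C(OC)=C(OC)\C(OC)=C | intermediate
17 | 2-[3-(tert-butyldimethylsilyloxy)-3-(3,4,5-trimethoxyphenyl)prop-1-ynyl]-3,4,5-trimethoxycyclohexa-2,4-dien-1-one (racemic) | O=C1CC(OC)=C(OC)C(OC)=C1C#CC(O[Si](C)(C)C(C)(C)C)c1cc(OC)c(OC)c(OC)c1 | intermediate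
18 | 2-[3-(tert-butyldimethylsilyloxy)-3-(3,4,5-trimethoxyphenyl)prop-1-ynyl]-3,4,5-trimethoxyphenol (racemic) | Oc1cc(OC)c(OC)c(OC)c1C#CC(O[Si](C)(C)C(C)(C)C)c1cc(OC)c(OC)c(OC)c1 | intermediate
19 | 2-[3-hydroxy-3-(3,4,5-trimethoxyphenyl)prop-1-ynyl]-3,4,5-trimethoxyphenol (racemic) | Oc1cc(OC)c(OC)c(OC)c1C#CC(O)c1cc(OC)c(OC)c(OC)c1 | intermediate
20 | (E)-1-(6-hydroxy-2,3,4-trimethoxyphenyl)-3-(3,4,5-trimethoxyphenyl)prop-2-en-1-one | COc1cc(/C=C/C(=O)c2c(O)cc(OC)c(OC)c2OC)cc(OC)c1OC | intermediate
21 | 5,6,7-trimethoxy-2-(3,4,5-trimethoxyphenyl)chroman-4-one (racemic) | COc1cc(C2CC(=O)c3c(OC)c(OC)c(OC)cc3O2)cc(OC)c1OC | intermediate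
22 | 5,6,7-trimethoxy-2-(3,4,5-trimethoxyphenyl)-4H-chromen-4-one (5,6,7,3',4',5'-hexamethoxyflavone) | COc1cc(-c2cc(=O)c3c(OC)c(OC)c(OC)cc3o2)cc(OC)c1OC | target

Total step count: 7. Longest linear sequence: 7 steps (1 to 22 through steps 1–7).

Steps most likely to fail

1. Step 5 (key step). What may go wrong: adventitious acid may hydrolyse the enol ether before the ring opens, or the ring may open with the methoxyvinyl group turned outward, so that the ketene is consumed by dimerisation or external trapping instead of closing. The fallback sets out from 5 and comes back at 18. Commercial 3,4,5-trimethoxyphenol (COc1cc(O)cc(OC)c1OC) would be iodinated ortho to the hydroxyl with N-iodosuccinimide (MeCN, 0 °C) to give 2-iodo-3,4,5-trimethoxyphenol F1. Acetylation (Ac2O, pyridine) would give 2-iodo-3,4,5-trimethoxyphenyl acetate F2. Sonogashira coupling of F2 with alkyne 5 (PdCl2(PPh3)2, CuI, Et3N, DMF, 60 °C) would give 2-[3-(tert-butyldimethylsilyloxy)-3-(3,4,5-trimethoxyphenyl)prop-1-ynyl]-3,4,5-trimethoxyphenyl acetate F3; the acetate blocks metal-induced closure to a benzofuran. Mild methanolysis (K2CO3, MeOH, 0 °C) would then release 18.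

2. Step 6. What may go wrong: the propargylic cation may be captured by the free phenol or by the nucleophilic C–H position of ring A of a second molecule (oligomerisation), or the phenol oxygen may add across the alkyne (5-endo closure to a benzofuran). The fallback sets out from 18 and comes back at 20. The phenol would be masked as the pivalate ester of 18 F4 (PivCl, Et3N, DMAP, CH2Cl2). The acid treatment of step 6 would then pass through the desilylated propargylic alcohol pivalate F5 (not isolated) to 2-[(E)-3-(3,4,5-trimethoxyphenyl)prop-2-enoyl]-3,4,5-trimethoxyphenyl pivalate F6. Methanolysis (K2CO3, MeOH, rt) would give 20. With the oxygen acylated, neither O-capture nor benzofuran closure is possible and ring A is a poorer Friedel–Crafts partner.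

3. Step 4. What may go wrong: the hindered tertiary alkoxide may be methylated incompletely or may fragment before it is trapped, and the basic vinyllithium may abstract the propargylic proton instead of adding. The fallback sets out from 10 and comes back at 15. The addition would be run as before but quenched at −78 °C with aq NH4Cl, to isolate 2-[3-(tert-butyldimethylsilyloxy)-3-(3,4,5-trimethoxyphenyl)prop-1-ynyl]-4-hydroxy-3-methoxy-4-(1-methoxyethenyl)cyclobut-2-en-1-one F7. The neutral alcohol would then be etherified with MeI and Ag2O (K2CO3, MeCN, rt), giving 15. This separates C–C bond formation from O-methylation and avoids a long-lived alkoxide.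

Further compounds
F1 | step 5 | 2-iodo-3,4,5-trimethoxyphenol | COc1cc(O)c(I)c(OC)c1OC
F2 | step 5 | 2-iodo-3,4,5-trimethoxyphenyl acetate | COc1cc(OC(C)=O)c(I)c(OC)c1OC
F3 | step 5 | 2-[3-(tert-butyldimethylsilyloxy)-3-(3,4,5-trimethoxyphenyl)prop-1-ynyl]-3,4,5-trimethoxyphenyl acetate (racemic) | CC(=O)Oc1cc(OC)c(OC)c(OC)c1C#CC(O[Si](C)(C)C(C)(C)C)c1cc(OC)c(OC)c(OC)c1
F4 | step 6 | 2-[3-(tert-butyldimethylsilyloxy)-3-(3,4,5-trimethoxyphenyl)prop-1-ynyl]-3,4,5-trimethoxyphenyl pivalate (racemic) | CC(C)(C)C(=O)Oc1cc(OC)c(OC)c(OC)c1C#CC(O[Si](C)(C)C(C)(C)C)c1cc(OC)c(OC)c(OC)c1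
F5 | step 6 | 2-[3-hydroxy-3-(3,4,5-trimethoxyphenyl)prop-1-ynyl]-3,4,5-trimethoxyphenyl pivalate (racemic) | CC(C)(C)C(=O)Oc1cc(OC)c(OC)c(OC)c1C#CC(O)c1cc(OC)c(OC)c(OC)c1
F6 | step 6 | 2-[(E)-3-(3,4,5-trimethoxyphenyl)prop-2-enoyl]-3,4,5-trimethoxyphenyl pivalate | COc1cc(/C=C/C(=O)c2c(OC(=O)C(C)(C)C)cc(OC)c(OC)c2OC)cc(OC)c1OC
F7 | step 4 | 2-[3-(tert-butyldimethylsilyloxy)-3-(3,4,5-trimethoxyphenyl)prop-1-ynyl]-4-hydroxy-3-methoxy-4-(1-methoxyethenyl)cyclobut-2-en-1-one (diastereomer mixture) | O=C1C(C#CC(O[Si](C)(C)C(C)(C)C)c2cc(OC)c(OC)c(OC)c2)=C(OC)C1(O)C(OC)=C
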